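The saturated ring B (C1–C4, C4a, C8a) carries its C1 methyl group and its C4 chain on opposite faces, the pattern of a menthane monoterpene, so it is bought as (R)-carvone and only C5–C8 of arene ring A have to be made. Ring A is cut at C5–C6 and C8–C8a. In one operation a Knoevenagel–aldol–dehydration cascade joins the 2-hydroxymethylene derivative of trans-dihydrocarvone (its isopropenyl group is the later C11 handle) to methyl 4-(benzyloxy)-3-oxobutanoate and delivers the complete salicylate ring: ester at C6, free hydroxyl at C7, benzyl ether at C8. Allylic oxidation, Ru–BINAP hydrogenation (C11) and a Julia–Kocienski coupling with a lactone-derived C13–C16 sulfone (C15) complete the chain.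

Key step: step 3

Remark on numbering: the tetralin is numbered C1 (CH–CH3), C2, C3, C4 (CH bearing the chain), C4a, C5 (aromatic CH), C6 (CO2Me), C7, C8, C8a; the chain is C11 (CH–CH3), C12, C13, C14, C15 (CH–CH3), C16 (CH2OH). Tetralin names below use these locants; the target is (1R,4S,11S,15S).
Remark on materials: compounds 4, 7 and 14 are taken as purchasable.
Remark on step 6: the (R) ligand is assigned by analogy with Ru–BINAP hydrogenations of other 2-substituted prop-2-en-1-ols that bear a stereogenic carbon on the alkene; the sense on this substrate is to be confirmed before scale-up.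

Step 1
Reactants: 1 (R)-carvone
Product: 3 trans-dihydrocarvone [(2R,5R)-2-methyl-5-(prop-1-en-2-yl)cyclohexan-1-one], via lithium enolate 2 (not isolated)
Conditions: LiBH(sec-Bu)3 (1.1 equiv), THF, −78 °C; then sat. aq. NH4Cl, −78 °C → rt
Reagents that add atoms: none
Why: Conjugate hydride reduction of the β-unsubstituted enone gives enolate 2, whose axial protonation on the chair-forming face should place the new C2 methyl equatorial and trans to the untouched C5 isopropenyl group; any cis epimer is removed by chromatography here or by crystallisation of 9.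

Step 2
Reactants: 3 trans-dihydrocarvone; 4 2,2,2-trifluoroethyl formate
Product: 6 (2Z,3S,6R)-2-(hydroxymethylidene)-6-methyl-3-(prop-1-en-2-yl)cyclohexan-1-one, via kinetic lithium enolate 5 (not isolated)
Conditions: LiN(i-Pr)2 (1.1 equiv), THF, −78 °C; then 4 (1.5 equiv), −78 → 0 °C; 1 M HCl
Reagents that add atoms: 2,2,2-trifluoroethyl formate (4), O=COCC(F)(F)F
Why: Kinetic deprotonation at the unhindered α-methylene followed by Claisen-type C-formylation with the activated formate should give the chelated (Z)-enol, and because the methyl-bearing α-carbon is never enolised the trans relationship set in step 1 is kept.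

Step 3
Reactants: 6 (2Z,3S,6R)-2-(hydroxymethylidene)-6-methyl-3-(prop-1-en-2-yl)cyclohexan-1-one; 7 methyl 4-(benzyloxy)-3-oxobutanoate
Product: 9 methyl (1R,4S)-8-(benzyloxy)-7-hydroxy-1-methyl-4-(prop-1-en-2-yl)-1,2,3,4-tetrahydronaphthalene-6-carboxylate, via Knoevenagel adduct 8 (not isolated)
Conditions: 7 (1.2 equiv), piperidine (0.2 equiv), AcOH (0.2 equiv), MeOH, 25 °C; then K2CO3 (2 equiv), 60 °C; 1 M HCl
Reagents that add atoms: none
Why: Piperidinium acetate turns the chelated enol aldehyde of 6 into an iminium or enaminone to which the doubly activated C6 methylene of 7 adds, and loss of piperidine and water gives adduct 8 with the C5–C6 bond in place (Knoevenagel condensation). K2CO3 then enolises the benzyloxymethyl ketone toward C8, this carbon adds to the C8a ketone (intramolecular aldol), and loss of water followed by tautomerisation of the cyclohexadienone gives the salicylate, aromatisation being the driving force. The closest known reaction type is the base-mediated condensation of 2-hydroxymethylene cycloalkanones with β-keto esters or acetonedicarboxylates to salicylates. Ring A closes by a 6-(enolendo)-exo-trig aldol. No stereocentre is formed; C1 and C4 come unchanged from 6, C1 being shielded from enolisation because the neighbouring carbonyl is held as enol, vinylogous amide or extended enolate until it is consumed. The step needs C6-to-C5 and C8-to-C8a regiochemistry and C- rather than O-cyclisation: the first follows from pairing the more acidic methylene with the more electrophilic formyl carbon, the second from the α-benzyloxy group, which acidifies C8, and from the irreversibility of aromatisation, which drains reversibly formed pyran-type adducts.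

Step 4
Reactants: 9 methyl (1R,4S)-8-(benzyloxy)-7-hydroxy-1-methyl-4-(prop-1-en-2-yl)-1,2,3,4-tetrahydronaphthalene-6-carboxylate
Product: 10 methyl (1R,4S)-7,8-bis(benzyloxy)-1-methyl-4-(prop-1-en-2-yl)-1,2,3,4-tetrahydronaphthalene-6-carboxylate
Conditions: BnBr (1.5 equiv), K2CO3 (2 equiv), DMF, 60 °C
Reagents that add atoms: benzyl bromide, BrCc1ccccc1
Why: Williamson etherification of the chelated salicylate hydroxyl removes the only acidic, oxidisable proton before the oxidation and carbanion steps, and the new ether leaves in the final hydrogenolysis at no extra cost.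

Step 5
Reactants: 10 methyl (1R,4S)-7,8-bis(benzyloxy)-1-methyl-4-(prop-1-en-2-yl)-1,2,3,4-tetrahydronaphthalene-6-carboxylate
Product: 11 methyl (1R,4R)-7,8-bis(benzyloxy)-4-(3-hydroxyprop-1-en-2-yl)-1-methyl-1,2,3,4-tetrahydronaphthalene-6-carboxylate
Conditions: SeO2 (0.3 equiv), t-BuOOH (3 equiv), CH2Cl2, 25 °C
Reagents that add atoms: tert-butyl hydroperoxide, CC(C)(C)OO (terminal oxidant); selenium dioxide, O=[Se]=O (transfers the oxygen)
Why: Riley allylic oxidation, in which an ene reaction at the terminal CH2 and a [2,3]-sigmatropic shift place oxygen on the former methyl carbon (now C12) and restore the 1,1-disubstituted alkene; abstraction from the methyl group is expected to beat abstraction of the hindered benzylic C4–H, and the change of the C4 descriptor to R is a priority effect only.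

Step 6
Reactants: 11 methyl (1R,4R)-7,8-bis(benzyloxy)-4-(3-hydroxyprop-1-en-2-yl)-1-methyl-1,2,3,4-tetrahydronaphthalene-6-carboxylate
Product: 12 methyl (1R,4S)-7,8-bis(benzyloxy)-4-[(2R)-1-hydroxypropan-2-yl]-1-methyl-1,2,3,4-tetrahydronaphthalene-6-carboxylate
Conditions: H2 (50–100 atm), Ru(OAc)2[(R)-Tol-BINAP] (1 mol %), MeOH, 25 °C
Reagents that add atoms: none
Why: Hydroxyl-assisted Ru–BINAP asymmetric hydrogenation of a 2-substituted allylic alcohol, in which the (R) ligand should deliver hydrogen to the alkene face that gives the (R)-configured CH(CH3)CH2OH centre (C11, S in the target), high pressure suppressing isomerisation to the aldehyde; aryl benzyl ethers and the ester are inert to this homogeneous catalyst.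

Step 7
Reactants: 12 methyl (1R,4S)-7,8-bis(benzyloxy)-4-[(2R)-1-hydroxypropan-2-yl]-1-methyl-1,2,3,4-tetrahydronaphthalene-6-carboxylate
Product: 13 methyl (1R,4S)-7,8-bis(benzyloxy)-1-methyl-4-[(2R)-1-oxopropan-2-yl]-1,2,3,4-tetrahydronaphthalene-6-carboxylate
Conditions: Dess–Martin periodinane (1.3 equiv), CH2Cl2, 0 → 25 °C
Reagents that add atoms: none
Why: Dess–Martin oxidation of the primary alcohol is base-free, so the α-branched C12 aldehyde should form without epimerisation at C11; it is used at once.

Step 8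
Reactants: 14 (S)-4-methyldihydrofuran-2(3H)-one
Product: 16 (3S)-4-(benzyloxy)-3-methylbutanoic acid, via benzyl ester 15 (not isolated)
Conditions: KOH (powdered, 4 equiv), BnBr (3 equiv), toluene, 110 °C; then KOH, MeOH/H2O, 70 °C; 2 M HCl
Reagents that add atoms: benzyl bromide, BrCc1ccccc1; potassium hydroxide, [K+].[OH-]
Why: Hydroxide opens the lactone, the alkoxide and carboxylate are both benzylated (Williamson etherification and ester formation) and saponification of 15 leaves the ether acid with the two chain ends differentiated; the methyl-bearing carbon (C15) is β to the carboxyl and cannot epimerise.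

Step 9
Reactants: 16 (3S)-4-(benzyloxy)-3-methylbutanoic acid
Product: 17 (3S)-4-(benzyloxy)-3-methylbutan-1-ol
Conditions: LiAlH4 (1.5 equiv), THF, 0 → 25 °C; aqueous work-up
Reagents that add atoms: none
Why: Hydride reduction of the carboxylic acid to the primary alcohol (C13), to which the benzyl ether is inert.

Step 10
Reactants: 17 (3S)-4-(benzyloxy)-3-methylbutan-1-ol
Product: 18 5-{[(3S)-4-(benzyloxy)-3-methylbutyl]sulfanyl}-1-phenyl-1H-tetrazole
Conditions: 1-phenyl-1H-tetrazole-5-thiol (1.2 equiv), PPh3 (1.2 equiv), DIAD (1.2 equiv), THF, 0 → 25 °C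
Reagents that add atoms: 1-phenyl-1H-tetrazole-5-thiol, Sc1nnnn1-c2ccccc2
Why: Mitsunobu thioetherification of an unhindered primary alcohol with the acidic heteroaryl thiol (SN2 at C13).

Step 11
Reactants: 18 5-{[(3S)-4-(benzyloxy)-3-methylbutyl]sulfanyl}-1-phenyl-1H-tetrazole
Product: 19 5-{[(3S)-4-(benzyloxy)-3-methylbutyl]sulfonyl}-1-phenyl-1H-tetrazole
Conditions: 30% H2O2 (5 equiv), (NH4)6Mo7O24·4H2O (10 mol %), EtOH, 0 → 25 °C
Reagents that add atoms: hydrogen peroxide, OO
Why: Molybdate-catalysed peroxide oxidation of the sulfide to the sulfone, to which the benzyl ether and the tetrazole are inert.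

Step 12
Reactants: 13 methyl (1R,4S)-7,8-bis(benzyloxy)-1-methyl-4-[(2R)-1-oxopropan-2-yl]-1,2,3,4-tetrahydronaphthalene-6-carboxylate; 19 5-{[(3S)-4-(benzyloxy)-3-methylbutyl]sulfonyl}-1-phenyl-1H-tetrazole
Product: 21 methyl (1R,4S)-7,8-bis(benzyloxy)-4-[(2S,3E,6S)-7-(benzyloxy)-6-methylhept-3-en-2-yl]-1-methyl-1,2,3,4-tetrahydronaphthalene-6-carboxylate, via potassium sulfonyl carbanion 20 (not isolated)
Conditions: 19 (1.3 equiv), KN(SiMe3)2 (1.25 equiv), DME, −60 °C; then 13, −60 → 25 °C; aq. NH4Cl
Reagents that add atoms: none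
Why: Julia–Kocienski olefination (carbanion addition, Smiles rearrangement, loss of SO2 and the tetrazololate) forms C12=C13; the pre-formed anion, kept short of the base in equivalents, adds at low temperature faster than it enolises the aldehyde, so C11 should survive, and the alkene geometry (E expected) is irrelevant because step 13 saturates it.

Step 13
Reactants: 21 methyl (1R,4S)-7,8-bis(benzyloxy)-4-[(2S,3E,6S)-7-(benzyloxy)-6-methylhept-3-en-2-yl]-1-methyl-1,2,3,4-tetrahydronaphthalene-6-carboxylate
Product: 23 methyl (1R,4S)-7,8-dihydroxy-4-[(2S,6S)-7-hydroxy-6-methylheptan-2-yl]-1-methyl-1,2,3,4-tetrahydronaphthalene-6-carboxylate (CNP0135649.1), via saturated tribenzyl ether 22 (not isolated)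
Conditions: H2 (1 atm), Pt/C, EtOAc, 25 °C; then Pd(OH)2/C, MeOH, H2 (1 atm), 25 °C
Reagents that add atoms: none
Why: Heterogeneous hydrogenation on Pt/C, which causes little double-bond migration, saturates C12=C13 without scrambling the allylic C11 centre, and Pd(OH)2/C then hydrogenolyses the two aryl benzyl ethers and the alkyl benzyl ether while the ester, the arene and the benzylic C1 and C4 carbons are untouched.

Compound list
1 | (R)-carvone, (5R)-2-methyl-5-(prop-1-en-2-yl)cyclohex-2-en-1-one | CC1=CC[C@H](CC1=O)C(=C)C | starting material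
2 | lithium (5R)-2-methyl-5-(prop-1-en-2-yl)cyclohex-1-en-1-olate | [Li+].[O-]C1=C(C)CC[C@H](C1)C(C)=C | intermediate
3 | trans-dihydrocarvone, (2R,5R)-2-methyl-5-(prop-1-en-2-yl)cyclohexan-1-one | O=C1[C@H](C)CC[C@H](C1)C(C)=C | intermediate
4 | 2,2,2-trifluoroethyl formate | O=COCC(F)(F)F | starting material
5 | lithium (3R,6R)-6-methyl-3-(prop-1-en-2-yl)cyclohex-1-en-1-olate | [Li+].[O-]C1=C[C@@H](CC[C@H]1C)C(C)=C | intermediate
6 | (2Z,3S,6R)-2-(hydroxymethylidene)-6-methyl-3-(prop-1-en-2-yl)cyclohexan-1-one | O/C=C1\C(=O)[C@H](C)CC[C@H]1C(C)=C | intermediate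
7 | methyl 4-(benzyloxy)-3-oxobutanoate | COC(=O)CC(=O)COCc1ccccc1 | starting material
8 | methyl 4-(benzyloxy)-2-{[(3R,6R)-3-methyl-2-oxo-6-(prop-1-en-2-yl)cyclohexyl]methylidene}-3-oxobutanoate (alkene isomers, C4a epimers and enol tautomers) | COC(=O)C(=CC1C(=O)[C@H](C)CC[C@H]1C(C)=C)C(=O)COCc2ccccc2 | intermediate
9 | methyl (1R,4S)-8-(benzyloxy)-7-hydroxy-1-methyl-4-(prop-1-en-2-yl)-1,2,3,4-tetrahydronaphthalene-6-carboxylate | COC(=O)c1cc2c(c(OCc3ccccc3)c1O)[C@H](C)CC[C@H]2C(C)=C | intermediate
10 | methyl (1R,4S)-7,8-bis(benzyloxy)-1-methyl-4-(prop-1-en-2-yl)-1,2,3,4-tetrahydronaphthalene-6-carboxylate | COC(=O)c1cc2c(c(OCc3ccccc3)c1OCc4ccccc4)[C@H](C)CC[C@H]2C(C)=C | intermediate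
11 | methyl (1R,4R)-7,8-bis(benzyloxy)-4-(3-hydroxyprop-1-en-2-yl)-1-methyl-1,2,3,4-tetrahydronaphthalene-6-carboxylate | COC(=O)c1cc2c(c(OCc3ccccc3)c1OCc4ccccc4)[C@H](C)CC[C@H]2C(=C)CO | intermediate
12 | methyl (1R,4S)-7,8-bis(benzyloxy)-4-[(2R)-1-hydroxypropan-2-yl]-1-methyl-1,2,3,4-tetrahydronaphthalene-6-carboxylate | COC(=O)c1cc2c(c(OCc3ccccc3)c1OCc4ccccc4)[C@H](C)CC[C@H]2[C@@H](C)CO | intermediate
13 | methyl (1R,4S)-7,8-bis(benzyloxy)-1-methyl-4-[(2R)-1-oxopropan-2-yl]-1,2,3,4-tetrahydronaphthalene-6-carboxylate | COC(=O)c1cc2c(c(OCc3ccccc3)c1OCc4ccccc4)[C@H](C)CC[C@H]2[C@@H](C)C=O | intermediate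
14 | (S)-4-methyldihydrofuran-2(3H)-one, (S)-β-methyl-γ-butyrolactone | O=C1C[C@H](C)CO1 | starting material
15 | benzyl (3S)-4-(benzyloxy)-3-methylbutanoate | O=C(C[C@H](C)COCc1ccccc1)OCc2ccccc2 | intermediate
16 | (3S)-4-(benzyloxy)-3-methylbutanoic acid | OC(=O)C[C@H](C)COCc1ccccc1 | intermediate
17 | (3S)-4-(benzyloxy)-3-methylbutan-1-ol | OCC[C@H](C)COCc1ccccc1 | intermediate
18 | 5-{[(3S)-4-(benzyloxy)-3-methylbutyl]sulfanyl}-1-phenyl-1H-tetrazole | c1ccccc1-n2nnnc2SCC[C@H](C)COCc3ccccc3 | intermediate
19 | 5-{[(3S)-4-(benzyloxy)-3-methylbutyl]sulfonyl}-1-phenyl-1H-tetrazole | c1ccccc1-n2nnnc2S(=O)(=O)CC[C@H](C)COCc3ccccc3 | intermediate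
20 | potassium salt of the α-sulfonyl carbanion of 19 | [K+].c1ccccc1-n2nnnc2S(=O)(=O)[CH-]C[C@H](C)COCc3ccccc3 | intermediate
21 | methyl (1R,4S)-7,8-bis(benzyloxy)-4-[(2S,3E,6S)-7-(benzyloxy)-6-methylhept-3-en-2-yl]-1-methyl-1,2,3,4-tetrahydronaphthalene-6-carboxylate | COC(=O)c1cc2c(c(OCc3ccccc3)c1OCc4ccccc4)[C@H](C)CC[C@H]2[C@@H](C)/C=C/C[C@H](C)COCc5ccccc5 | intermediate
22 | methyl (1R,4S)-7,8-bis(benzyloxy)-4-[(2S,6S)-7-(benzyloxy)-6-methylheptan-2-yl]-1-methyl-1,2,3,4-tetrahydronaphthalene-6-carboxylate | COC(=O)c1cc2c(c(OCc3ccccc3)c1OCc4ccccc4)[C@H](C)CC[C@H]2[C@@H](C)CCC[C@H](C)COCc5ccccc5 | intermediate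
23 | methyl (1R,4S)-7,8-dihydroxy-4-[(2S,6S)-7-hydroxy-6-methylheptan-2-yl]-1-methyl-1,2,3,4-tetrahydronaphthalene-6-carboxylate | COC(=O)c1cc2c(c(O)c1O)[C@H](C)CC[C@H]2[C@@H](C)CCC[C@H](C)CO | target

Total step count: 13
Longest linear sequence: 9 steps (steps 1–7, 12 and 13, from (R)-carvone); the sulfone branch is steps 8–11.

Steps most likely to fail

Step 3. The Knoevenagel adduct may close through oxygen (lactonisation onto the ester or oxa-6π closure to a pyran) faster than C8 adds to the C8a ketone, or may rest as its stabilised extended enolate. Slow enolisation toward C1 during a sluggish closure would also erode the trans relationship. The fallback sets out from 6 and returns at 9, making the two ring bonds in the reverse order. O-Alkylation of 6 (i-PrI, K2CO3, acetone) gives the (E)-isopropoxymethylene ketone F1. The 1,3-dianion of 7 (NaH, then n-BuLi, THF, −78 °C) adds through its C8 carbon to the ketone carbonyl of this vinylogous ester and gives the carbinol F2. Dilute HCl in THF then hydrolyses the enol ether with allylic transposition (Stork–Danheiser type) to the enal keto ester F3. Its formyl group condenses intramolecularly with the C6 methylene (piperidinium acetate, MeOH), and dehydration and tautomerisation give 9.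

Step 5. The ene step may remove the benzylic C4–H instead of a methyl hydrogen, which would oxidise C4 and destroy that stereocentre, or oxidation may run on to the enal. The fallback sets out from 10 and returns at 11. Ene-type chlorination (NaOCl, CeCl3·7H2O, CH2Cl2/H2O, 0 °C) gives the allylic chloride F4, displacement with KOAc in DMF gives the allylic acetate F5, and K2CO3 in MeOH releases 11.

Step 6. Facial selectivity may be poor if the bias of the neighbouring C4 stereocentre opposes the ligand, or the Ru hydride may isomerise the allylic alcohol to the saturated aldehyde with loss of control at C11. The fallback sets out from 11 and returns at 12; it moves the stereo-determining hydrogenation to an acrylic acid, where carboxylate binding governs face selection as in the 2-arylpropionic acid series. MnO2 in CH2Cl2 gives the enal F6, and NaClO2/NaH2PO4/2-methylbut-2-ene gives the acrylic acid F7. Hydrogenation with Ru(OAc)2[(R)-H8-BINAP] (H2, MeOH) gives the (R)-configured saturated acid F8, and BH3·SMe2 (THF, 0 °C) reduces the acid in the presence of the methyl ester to 12.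

Further compounds
F1 | step 3 | (2E,3S,6R)-6-methyl-2-[(propan-2-yloxy)methylidene]-3-(prop-1-en-2-yl)cyclohexan-1-one | CC(C)O/C=C1/C(=O)[C@H](C)CC[C@H]1C(C)=C
F2 | step 3 | methyl 4-(benzyloxy)-4-{(2E,3S,6R)-1-hydroxy-6-methyl-2-[(propan-2-yloxy)methylidene]-3-(prop-1-en-2-yl)cyclohexyl}-3-oxobutanoate (mixture at the two new centres) | COC(=O)CC(=O)C(OCc2ccccc2)C1(O)[C@H](C)CC[C@@H](C(C)=C)/C1=C\OC(C)C
F3 | step 3 | methyl 4-(benzyloxy)-4-[(3S,6R)-2-formyl-6-methyl-3-(prop-1-en-2-yl)cyclohex-1-en-1-yl]-3-oxobutanoate | COC(=O)CC(=O)C(OCc2ccccc2)C1=C(C=O)[C@@H](CC[C@H]1C)C(C)=C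
F4 | step 5 | methyl (1R,4R)-7,8-bis(benzyloxy)-4-(3-chloroprop-1-en-2-yl)-1-methyl-1,2,3,4-tetrahydronaphthalene-6-carboxylate | COC(=O)c1cc2c(c(OCc3ccccc3)c1OCc4ccccc4)[C@H](C)CC[C@H]2C(=C)CCl
F5 | step 5 | methyl (1R,4R)-4-[3-(acetyloxy)prop-1-en-2-yl]-7,8-bis(benzyloxy)-1-methyl-1,2,3,4-tetrahydronaphthalene-6-carboxylate | COC(=O)c1cc2c(c(OCc3ccccc3)c1OCc4ccccc4)[C@H](C)CC[C@H]2C(=C)COC(C)=O
F6 | step 6 | methyl (1R,4R)-7,8-bis(benzyloxy)-1-methyl-4-(3-oxoprop-1-en-2-yl)-1,2,3,4-tetrahydronaphthalene-6-carboxylate | COC(=O)c1cc2c(c(OCc3ccccc3)c1OCc4ccccc4)[C@H](C)CC[C@H]2C(=C)C=O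
F7 | step 6 | 2-[(1R,4R)-5,6-bis(benzyloxy)-7-(methoxycarbonyl)-4-methyl-1,2,3,4-tetrahydronaphthalen-1-yl]prop-2-enoic acid (the acrylic acid at C11–C12) | COC(=O)c1cc2c(c(OCc3ccccc3)c1OCc4ccccc4)[C@H](C)CC[C@H]2C(=C)C(O)=O
F8 | step 6 | (2R)-2-[(1S,4R)-5,6-bis(benzyloxy)-7-(methoxycarbonyl)-4-methyl-1,2,3,4-tetrahydronaphthalen-1-yl]propanoic acid | COC(=O)c1cc2c(c(OCc3ccccc3)c1OCc4ccccc4)[C@H](C)CC[C@H]2[C@@H](C)C(O)=O
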